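**Retrosynthetic overview**

- The oxazolidine and pyrrolidine rings come last, from one N,O-acetal annulation of a (4R)-α-ketol/vinylogous acid with a 4-aminobutanal acetal; the aminal centre is set thermodynamically. The free C8 hydroxyl is released just before by peri-demethylation.
- The C4 stereocentre comes from a catalytic enantioselective hydroxylative dearomatization of a 3-hydroxy-4-methylphenanthrene (ring C holds a 1-methyl-2-naphthol motif).
- Ring B comes from a Friedel–Crafts closure C9–C8a, with an aryl lactone (benzofuranone) as the acyl donor.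
- Ring C comes from closing C4a–C10a by aldol cyclization/aromatization of an open-chain 1,3,5-triketo acid made from 1-(3,5-dimethoxyphenyl)propan-1-one, methyl methoxyacetate and succinic anhydride. Enabling feature: in its aromatic tautomer ring C is a resorcinol whose oxygens at C1 and C3 alternate along the chain C4a(=O)–C4–C3(=O)–C2–C1(=O)–C10a, so C10a (α to the C1 carbonyl) is 1,5 to the aryl ketone C4a; the C1 hydroxyl ortho to the C10a acetic acid arm then lactonizes and distinguishes C1–OH from C3–OH.
- Order of ring formation: ring A (purchased) → ring C → ring B → oxazolidine and pyrrolidine together.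

Key step: step 3

Numbering and assumption: phenanthrene locants are used throughout (ring C = C1–C4, C4a, C10a; ring B = C9, C10; ring A = C5–C8; the aminal carbon is the pyrrolidine carbon between N and O). The target is taken to be the thermodynamically preferred tautomer as drawn (C9 ketone chelated to C8–OH, C10 methylene), and the dearomatized intermediates after the deacetylation are drawn in the same tautomeric form.

**Step 1**
Reactants: 1 1-(3,5-dimethoxyphenyl)propan-1-one; 2 methyl methoxyacetate
Product: 3 1-(3,5-dimethoxyphenyl)-4-methoxy-2-methylbutane-1,3-dione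
Conditions: NaH (2.5 equiv), 2 (3 equiv), THF, 0 °C to reflux; then aq. HCl
Reagents that add atoms: none
Why: Crossed Claisen condensation in which the sodium enolate of 1 (its only enolizable position) is acylated by the more electrophilic α-alkoxy ester and the equilibrium is pulled by deprotonation of the β-diketone; C4 stays enolizable, so no stereocentre of consequence arises.

**Step 2**
Reactants: 3 1-(3,5-dimethoxyphenyl)-4-methoxy-2-methylbutane-1,3-dione; 4 succinic anhydride
Product: 5 8-(3,5-dimethoxyphenyl)-5-methoxy-7-methyl-4,6,8-trioxooctanoic acid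
Conditions: LiN(iPr)2 (2.1 equiv per 3), THF, −78 to 0 °C; 4 (0.5 equiv), −78 °C to rt; then aq. HCl (the surplus dianion serves as base and is recovered as 3)
Reagents that add atoms: none
Why: Harris-type γ-acylation of a β-diketone dianion: the second deprotonation can only take place at the C2 methylene, and this terminal carbanion, the most nucleophilic site, opens the anhydride to the keto acid; C2 and C4 are enolizable and stereochemically irrelevant.

**Step 3**
Reactants: 5 8-(3,5-dimethoxyphenyl)-5-methoxy-7-methyl-4,6,8-trioxooctanoic acid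
Product: 7 4-(3,5-dimethoxyphenyl)-6-hydroxy-7-methoxy-5-methyl-1-benzofuran-2(3H)-one, via resorcinol acid 6 (not isolated)
Conditions: KOH (2 M aq.), MeOH, argon, 0 to 40 °C; then 6 M HCl, 60 °C
Reagents that add atoms: none
Why: Aqueous hydroxide converts 5 into its polyanion, in which the terminal carbanion C10a (the γ-carbon of the C3/C1 diketone dianion) adds to the aryl ketone carbon C4a, hydroxide is eliminated to give the C4a=C10a bond and the cyclohexadienone tautomerizes to the resorcinol 6, after which acidification closes the γ-lactone between C1–OH and the C9 acid. The closest known reaction type is the Collie/Harris biomimetic aldol cyclization of 1,3,5-triketones and 3,5,7-triketo acids to resorcinols (2,4,6-heptanetrione to orcinol, 1-aryl triketones to 5-arylresorcinols). Ring C closes in a 6-(enolendo)-exo-trig aldol and the lactone in a 5-exo-trig acyl substitution. No stereocentre is formed, since C2 and C4 of 5 become sp2 carbons of the arene. The step needs C-cyclization instead of O-cyclization to the γ-pyrone or chain cleavage, which the strongly basic medium favours, and it needs a single aldol pairing, which the chain secures because every other carbanion/carbonyl pair would give a four-membered ring and C9 is an unreactive carboxylate. The lactone can only form to C1–OH, the sole hydroxyl ortho to the acetic acid arm, which leaves C3–OH as the one free phenol for steps 4 to 7.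

**Step 4**
Reactants: 7 4-(3,5-dimethoxyphenyl)-6-hydroxy-7-methoxy-5-methyl-1-benzofuran-2(3H)-one
Product: 8 4-(3,5-dimethoxyphenyl)-7-methoxy-5-methyl-2-oxo-2,3-dihydro-1-benzofuran-6-yl 2,2,2-trichloroethyl carbonate
Conditions: ClCO2CH2CCl3, pyridine, 4-(dimethylamino)pyridine (cat.), CH2Cl2, 0 °C to rt
Reagents that add atoms: 2,2,2-trichloroethyl chloroformate, ClC(=O)OCC(Cl)(Cl)Cl
Why: Acylation of the only free phenol (C3–OH) as a carbonate that tolerates the strong acid of step 5 and is later removed reductively without touching aryl acetates.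

**Step 5**
Reactants: 8 4-(3,5-dimethoxyphenyl)-7-methoxy-5-methyl-2-oxo-2,3-dihydro-1-benzofuran-6-yl 2,2,2-trichloroethyl carbonate
Product: 10 2,6,8-trimethoxy-4-methyl-3-{[(2,2,2-trichloroethoxy)carbonyl]oxy}phenanthrene-1,9-diyl diacetate, via phenanthrene-1,9-diol 9 (not isolated)
Conditions: CF3SO3H (5 equiv), CH2Cl2, 0 °C, argon; ice-water work-up; crude diol: acetic anhydride, pyridine, 4-(dimethylamino)pyridine (cat.), rt
Reagents that add atoms: acetic anhydride, CC(=O)OC(C)=O
Why: Intramolecular Friedel–Crafts (Fries-type) acylation in which the acid ionizes the aryl lactone to an acylium ion that C8a of the 3,5-dimethoxyphenyl ring (ortho and para to the two methoxy groups, both ortho positions equivalent) traps in a six-membered closure, the ketone tautomerizes to the 9-phenanthrol, and the air-sensitive 1,9-diol is capped at once as its diacetate.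

**Step 6**
Reactants: 10 2,6,8-trimethoxy-4-methyl-3-{[(2,2,2-trichloroethoxy)carbonyl]oxy}phenanthrene-1,9-diyl diacetate
Product: 11 3-hydroxy-2,6,8-trimethoxy-4-methylphenanthrene-1,9-diyl diacetate
Conditions: Zn dust, AcOH/THF, rt
Reagents that add atoms: none
Why: Reductive β-elimination of the trichloroethyl carbonate by zinc frees C3–OH alone, since aryl acetates, methyl ethers and the arene are inert to zinc in acetic acid.

**Step 7**
Reactants: 11 3-hydroxy-2,6,8-trimethoxy-4-methylphenanthrene-1,9-diyl diacetate
Product: 12 (4R)-4-hydroxy-2,6,8-trimethoxy-4-methyl-3-oxo-3,4-dihydrophenanthrene-1,9-diyl diacetate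
Conditions: Sc(O3SCF3)3 (10 mol %), (2S,2'S)-1,1'-(propane-1,3-diyl)bis[2-(2,6-diisopropylphenylcarbamoyl)piperidine] 1,1'-dioxide (11 mol %), 3-phenyl-2-(phenylsulfonyl)-1,2-oxaziridine (1.2 equiv), CH2Cl2, 4 Å molecular sieves, 0 °C
Reagents that add atoms: 3-phenyl-2-(phenylsulfonyl)-1,2-oxaziridine, O=S(=O)(c1ccccc1)N1OC1c1ccccc1
Why: Catalytic asymmetric hydroxylative dearomatization of a 1-alkyl-2-naphthol-type phenol by an N-sulfonyloxaziridine under a chiral scandium/N,N'-dioxide complex: C4 is the naphthol α-carbon of the only free phenol (attack there keeps rings A and B aromatic and relieves the C4-methyl/C5–H bay strain), and the ligand-shielded scandium phenolate is expected to take oxygen on the C4 Re face (C3 > C4a > CH3) to give 4R, a sense proposed by analogy with 1-methyl-2-naphthol, the (2R,2'R)-ligand giving the antipode.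

**Step 8**
Reactants: 12 (4R)-4-hydroxy-2,6,8-trimethoxy-4-methyl-3-oxo-3,4-dihydrophenanthrene-1,9-diyl diacetate
Product: 13 (4R)-3,4-dihydroxy-2,6,8-trimethoxy-4-methylphenanthrene-1,9(4H,10H)-dione
Conditions: K2CO3 (3 equiv), MeOH, 0 °C; then cold dilute HCl to pH 3
Reagents that add atoms: none
Why: Carbonate-mediated methanolysis of the C1 enol acetate and the C9 aryl acetate, cold and brief so that the tertiary α-ketol at C4 is not disturbed, releases the vinylogous acid and the C9 oxygen.

**Step 9**
Reactants: 13 (4R)-3,4-dihydroxy-2,6,8-trimethoxy-4-methylphenanthrene-1,9(4H,10H)-dione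
Product: 14 (4R)-3,4,8-trihydroxy-2,6-dimethoxy-4-methylphenanthrene-1,9(4H,10H)-dione
Conditions: BCl3 (1 M in CH2Cl2, 4 equiv), CH2Cl2, −78 to −20 °C; then H2O
Reagents that add atoms: none
Why: Chelation-controlled ether cleavage: boron bound at the C9 oxygen forms a six-membered chelate with the peri C8 methoxy group, which alone is dealkylated by chloride, whereas C6–OMe has no chelating partner and C2–OMe sits on the central carbon of the boron-chelated C1/C3 diketonate.

**Step 10**
Reactants: 14 (4R)-3,4,8-trihydroxy-2,6-dimethoxy-4-methylphenanthrene-1,9(4H,10H)-dione; 15 4,4-diethoxybutan-1-amine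
Product: 18 target CNP0528850.1, via enaminone acetal 16 (not isolated), via enaminone aldehyde 17 (not isolated)
Conditions: 15 (1.5 equiv), EtOH, 50 °C; then AcOH/H2O/THF, 40 °C
Reagents that add atoms: none
Why: Condensation of the primary amine with the vinylogous acid gives the vinylogous amide, aqueous acetic acid unmasks the aldehyde, nitrogen closes the pyrrolidine as a cyclic iminium ion and the C4 hydroxyl traps it as the oxazolidine; enaminone formation is reversible and only the C3 isomer has the C4 hydroxyl within reach, and the reversible N,O-acetal settles with the pyrrolidine ring on the face opposite the C4 methyl (aminal H cis to CH3), which is the (S)-aminal for 4R.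

**Compound list**

1 | 1-(3,5-dimethoxyphenyl)propan-1-one | CCC(=O)c1cc(OC)cc(OC)c1 | starting material
2 | methyl methoxyacetate | COCC(=O)OC | starting material
3 | 1-(3,5-dimethoxyphenyl)-4-methoxy-2-methylbutane-1,3-dione | COCC(=O)C(C)C(=O)c1cc(OC)cc(OC)c1 | intermediate
4 | succinic anhydride | O=C1CCC(=O)O1 | starting material
5 | 8-(3,5-dimethoxyphenyl)-5-methoxy-7-methyl-4,6,8-trioxooctanoic acid | OC(=O)CCC(=O)C(OC)C(=O)C(C)C(=O)c1cc(OC)cc(OC)c1 | intermediate
6 | [6-(3,5-dimethoxyphenyl)-2,4-dihydroxy-3-methoxy-5-methylphenyl]acetic acid | OC(=O)Cc1c(O)c(OC)c(O)c(C)c1-c1cc(OC)cc(OC)c1 | intermediate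
7 | 4-(3,5-dimethoxyphenyl)-6-hydroxy-7-methoxy-5-methyl-1-benzofuran-2(3H)-one | O=C1Cc2c(O1)c(OC)c(O)c(C)c2-c1cc(OC)cc(OC)c1 | intermediate
8 | 4-(3,5-dimethoxyphenyl)-7-methoxy-5-methyl-2-oxo-2,3-dihydro-1-benzofuran-6-yl 2,2,2-trichloroethyl carbonate | O=C1Cc2c(O1)c(OC)c(OC(=O)OCC(Cl)(Cl)Cl)c(C)c2-c1cc(OC)cc(OC)c1 | intermediate
9 | 1,9-dihydroxy-2,6,8-trimethoxy-4-methylphenanthren-3-yl 2,2,2-trichloroethyl carbonate | Oc1c(OC)c(OC(=O)OCC(Cl)(Cl)Cl)c(C)c2c1cc(O)c1c(OC)cc(OC)cc12 | intermediate
10 | 2,6,8-trimethoxy-4-methyl-3-{[(2,2,2-trichloroethoxy)carbonyl]oxy}phenanthrene-1,9-diyl diacetate | CC(=O)Oc1c(OC)c(OC(=O)OCC(Cl)(Cl)Cl)c(C)c2c1cc(OC(C)=O)c1c(OC)cc(OC)cc12 | intermediate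
11 | 3-hydroxy-2,6,8-trimethoxy-4-methylphenanthrene-1,9-diyl diacetate | CC(=O)Oc1c(OC)c(O)c(C)c2c1cc(OC(C)=O)c1c(OC)cc(OC)cc12 | intermediate
12 | (4R)-4-hydroxy-2,6,8-trimethoxy-4-methyl-3-oxo-3,4-dihydrophenanthrene-1,9-diyl diacetate | CC(=O)OC1=C(OC)C(=O)[C@](C)(O)c2c1cc(OC(C)=O)c1c(OC)cc(OC)cc12 | intermediate
13 | (4R)-3,4-dihydroxy-2,6,8-trimethoxy-4-methylphenanthrene-1,9(4H,10H)-dione | COC1=C(O)[C@](C)(O)C2=C(CC(=O)c3c(OC)cc(OC)cc32)C1=O | intermediate
14 | (4R)-3,4,8-trihydroxy-2,6-dimethoxy-4-methylphenanthrene-1,9(4H,10H)-dione | COC1=C(O)[C@](C)(O)C2=C(CC(=O)c3c(O)cc(OC)cc32)C1=O | intermediate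
15 | 4,4-diethoxybutan-1-amine | NCCCC(OCC)OCC | starting material
16 | (4R)-3-[(4,4-diethoxybutyl)amino]-4,8-dihydroxy-2,6-dimethoxy-4-methylphenanthrene-1,9(4H,10H)-dione | COC1=C(NCCCC(OCC)OCC)[C@](C)(O)C2=C(CC(=O)c3c(O)cc(OC)cc32)C1=O | intermediate
17 | 4-{[(4R)-4,8-dihydroxy-2,6-dimethoxy-4-methyl-1,9-dioxo-1,4,9,10-tetrahydrophenanthren-3-yl]amino}butanal | COC1=C(NCCCC=O)[C@](C)(O)C2=C(CC(=O)c3c(O)cc(OC)cc32)C1=O | intermediate
18 | CNP0528850.1: 8-hydroxy-2,6-dimethoxy-4-methylphenanthrene-1,9(4H,10H)-dione with N on C3 and O on C4 joined through the aminal carbon of a fused pyrrolidine (C4 R, aminal carbon S) | COC1=C2N3CCC[C@@H]3O[C@]2(C)C2=C(CC(=O)c3c(O)cc(OC)cc32)C1=O | target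

**Total step count:** 10. **Longest linear sequence:** 10 steps (1 to 18).

**Steps most likely to fail**

1. Step 3. The polyanion may partition away from C-attack on the hindered, α-branched aryl ketone: toward the unreactive C4 enolate, toward O-cyclization (γ-pyrone on acidification), or toward hydroxide-induced retro-Claisen chain cleavage. The fallback sets out from 5 and comes back at 7. It moves the closure to the acid side with a regio-defined enol derivative. Cyclodehydration of the γ-keto acid with acetic anhydride/NaOAc should give the enol lactone 5-[4-(3,5-dimethoxyphenyl)-1-methoxy-3-methyl-2,4-dioxobutylidene]dihydrofuran-2(3H)-one F1, in which the C1 oxygen is locked in the lactone so that no pyrone can form. TiCl4 (CH2Cl2, −40 °C to rt) should then promote a vinylogous Mukaiyama-type addition of C10a to the activated aryl ketone C4a, followed by dehydration and tautomerization, giving the benzofuranone 7 directly.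

2. Step 7. Facial discrimination may be low or reversed on this bay-hindered, chelating substrate, and oxidation may compete at other positions. The fallback sets out from 11 and comes back at 12. It replaces asymmetric catalysis by resolution. The same oxaziridine with Sc(O3SCF3)3 and no chiral ligand should give the racemic ketol 4-hydroxy-2,6,8-trimethoxy-4-methyl-3-oxo-3,4-dihydrophenanthrene-1,9-diyl diacetate F2. Preparative chromatography on a chiral stationary phase would separate 12 from the (4S)-enantiomer F3, which is set aside.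

3. Step 9. The Lewis acid may lose chemoselectivity on the polyhydroxylated ketol: cleavage of C2–OMe, or ionization or α-ketol rearrangement at C4. The fallback sets out from 13 and comes back at 18. It moves the demethylation behind the annulation and uses magnesium chelation instead of a boron halide. Under the conditions of step 10, 13 and 15 should pass through the enaminone acetal (4R)-3-[(4,4-diethoxybutyl)amino]-4-hydroxy-2,6,8-trimethoxy-4-methylphenanthrene-1,9(4H,10H)-dione F4 and the enaminone aldehyde 4-{[(4R)-4-hydroxy-2,6,8-trimethoxy-4-methyl-1,9-dioxo-1,4,9,10-tetrahydrophenanthren-3-yl]amino}butanal F5 (neither isolated) to the 8-O-methyl ether of the target F6. MgI2 etherate (toluene/Et2O, 60 °C) should then remove only the methyl group peri to the C9 ketone, giving 18.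

**Further compounds**

F1 | step 3 | 5-[4-(3,5-dimethoxyphenyl)-1-methoxy-3-methyl-2,4-dioxobutylidene]dihydrofuran-2(3H)-one | O=C1CCC(O1)=C(OC)C(=O)C(C)C(=O)c1cc(OC)cc(OC)c1
F2 | step 7 | racemic 4-hydroxy-2,6,8-trimethoxy-4-methyl-3-oxo-3,4-dihydrophenanthrene-1,9-diyl diacetate | CC(=O)OC1=C(OC)C(=O)C(C)(O)c2c1cc(OC(C)=O)c1c(OC)cc(OC)cc12
F3 | step 7 | (4S)-4-hydroxy-2,6,8-trimethoxy-4-methyl-3-oxo-3,4-dihydrophenanthrene-1,9-diyl diacetate | CC(=O)OC1=C(OC)C(=O)[C@@](C)(O)c2c1cc(OC(C)=O)c1c(OC)cc(OC)cc12
F4 | step 9 | (4R)-3-[(4,4-diethoxybutyl)amino]-4-hydroxy-2,6,8-trimethoxy-4-methylphenanthrene-1,9(4H,10H)-dione | COC1=C(NCCCC(OCC)OCC)[C@](C)(O)C2=C(CC(=O)c3c(OC)cc(OC)cc32)C1=O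
F5 | step 9 | 4-{[(4R)-4-hydroxy-2,6,8-trimethoxy-4-methyl-1,9-dioxo-1,4,9,10-tetrahydrophenanthren-3-yl]amino}butanal | COC1=C(NCCCC=O)[C@](C)(O)C2=C(CC(=O)c3c(OC)cc(OC)cc32)C1=O
F6 | step 9 | 8-O-methyl ether of the target (C4 R, aminal carbon S) | COC1=C2N3CCC[C@@H]3O[C@]2(C)C2=C(CC(=O)c3c(OC)cc(OC)cc32)C1=O
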